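## Analysis of the target

The target is (S)-5-hydroxy-3-[(S)-13-hydroxy-10-oxotetradecyl]-7-methoxyisobenzofuran-1(3H)-one, a phthalide. Benzene ring A (C3a, C4, C5, C6, C7, C7a) is fused to γ-lactone ring B (C1, O2, C3, C3a, C7a). Ring A carries a free phenol on C5 and a methyl ether on C7, peri to the lactone carbonyl C1. C3 carries an unbranched chain C1'–C14' with a ketone at C10' and a secondary alcohol at C13'.

The two stereocenters, C3 (S, benzylic and oxygen-bearing) and C13' (S), lie ten carbons apart. Neither can control the other, and an epimer at either one is a diastereomer that cannot be expected to separate, so each must be set independently with high fidelity.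

The sensitive groups are the C10'/C13' γ-hydroxy ketone (cyclic hemiketal equilibrium, dehydration under forcing acid), the benzylic C3–O2 bond (hydrogenolysis, base-induced epimerisation of C3–H) and the free phenol.

The real difficulty is differentiation on ring A: two phenolic oxygens that must end up different (C5–OH, C7–OMe), and a carbinol carbon that must sit ortho to the carboxyl carbon, on an arene with three similarly activated positions.

The feature that invites the chosen move is ring A itself. C7, C6, C5 and C4 carry O, H, O, H and are flanked by the carbon-substituted C7a and C3a. This is the pattern of a 1-methoxy-3-silyloxy-1,3-diene (C7–C6–C5–C4) added across an alkyne (C7a≡C3a) whose two substituents are an ester carbon (C1) and a carbinol carbon (C3). Rings A and B can therefore both be grown from an acyclic 4-hydroxy-2-ynoate.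

A second feature is the 1,4-relationship of the C10' ketone and the C13' hydroxyl, which is that of a hydrated homopropargylic alcohol.

## Retrosynthetic reasoning

**16 ⇒ 10 + 12.** Ring A is cut at C3a–C4 and C7–C7a, and ring B at O2–C1. This leads back to the acyclic ynoate 10 and the cyclic diene 12. In 10 the C2≡C3 alkyne becomes C7a and C3a, the ester carbon becomes C1 and the C4 carbinol becomes C3. Diene 12 supplies C4–C7, with the C5 oxygen as a silyl enol ether and the C7 oxygen as a methyl enol ether. The cut is made here because the two phenolic oxygens then arrive already different, no arene has to be functionalised ortho to anything, and the aryl–C3 bond is not a separate problem. The forward reaction has to be a regioselective [4+2] cycloaddition, an aromatising cycloreversion that expels the two-carbon bridge of 12, and a lactonisation. The C3 configuration only has to survive.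

**10 ⇒ 8 + 9.** The C3–C4 bond of 10 (C3a–C3 of 16) is cut between the alkyne and the carbinol carbon, giving aldehyde 8 and methyl propiolate 9. The forward step is a catalyst-controlled enantioselective alkynylation. It sets the future C3, the only stereocenter the route has to create.

**8 ⇒ 6 ⇒ 5.** The aldehyde carbon of 8 is traced to the terminal alkene of 6 (oxidative cleavage, one carbon lost), and the silyl ether of 6 to the free alcohol 5. A terminal alkene is chosen as the latent aldehyde because it is inert to all earlier steps and needs no protecting group. The silyl ether is the only protecting group of the route and is removed in the acid treatment that ends the key step.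

**5 ⇒ 3.** The C10' ketone (C5 of 5) is traced to the C4≡C5 alkyne of homopropargylic alcohol 3. The 1,4-oxygen pattern is dissonant and would otherwise call for an acyl anion equivalent. Here the C2 hydroxyl itself directs hydration to the remote alkyne carbon through dihydrofuran 4. The forward reaction must be regioselective and must leave the terminal alkene alone.

**3 ⇒ 1 + 2.** The C5–C6 bond of 3 (C10'–C9' of 16) is cut between an sp and an sp3 carbon, giving the chiral-pool alkynol 1, which brings C13' with its configuration, and bromoalkene 2, which brings the nine methylene groups and the latent aldehyde carbon.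

**12 ⇒ 11.** Diene 12 is the kinetic silyl dienol ether of the commercial vinylogous ester 11.

## Alternatives that were turned down

**Alternative 1:** the textbook route, which keeps ring A as a pre-formed resorcinol derivative and sets C3 last.
- Disconnection: aryl–C3 bond, with the C3 stereocenter set by reduction.
- Forward key step: the aryl bromide A1 (methyl 4-(benzyloxy)-2-bromo-6-methoxybenzoate) is metalated and acylated with the chain acid derivative to give keto ester A2. Asymmetric transfer hydrogenation of the aryl ketone (RuCl(p-cymene)[(S,S)-TsDPEN], HCO2H/Et3N) with spontaneous lactonisation then sets C3.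
- Why turned down: A1 is not available as such. Making it means alkylating the C5 and C7 oxygens stepwise and then halogenating one of three activated ring positions selectively, three to four steps before the chain is attached. The aryl-metal must then acylate in the presence of the C10' ketone, or that ketone must be masked. The benzyl ether must finally be removed without hydrogenolysis of the benzylic C3–O2 bond. The chemistry is reliable in type, but the route is about twice as long and most of its effort goes into protecting groups and arene regiochemistry.

**Alternative 2:** de novo ring A by metal-catalysed [2+2+2] cyclotrimerisation.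
- Disconnection: C3a–C4, C5–C6 and C7–C7a.
- Forward key step: the ester-tethered diyne A3 ((3S,16S)-16-[(tert-butyldimethylsilyl)oxy]-13-oxoheptadec-1-yn-3-yl 3-methoxyprop-2-ynoate) is combined with an alkoxyacetylene as the C5–C6 unit, for example with RhCl(PPh3)3, closing rings A and B together.
- Why turned down: C7 must carry oxygen, so the propiolate half of A3 has to be a 3-methoxypropiolate, a push–pull ynol ether ester that is fragile to hydrolysis and heat. The third alkyne can insert in two orientations, placing oxygen on C5 or on C6, and nothing in substrate or catalyst biases the choice. The propargylic ester of A3 can also ionise at the metal, which threatens C3. That is three independent risks in a step that gains no more than the chosen one.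

**Alternative 3:** convergent union of two electrophiles in the chain.
- Disconnection: C9'–C10'.
- Forward key step: nickel-catalysed reductive acyl–alkyl cross-coupling (NiCl2(dme), a bipyridine ligand, Mn powder) of bromide A4 ((S)-3-(9-bromononyl)-5-[(tert-butyldimethylsilyl)oxy]-7-methoxyisobenzofuran-1(3H)-one) with acid chloride A5 ((S)-4-[(tert-butyldimethylsilyl)oxy]pentanoyl chloride).
- Why turned down: this is the easiest bond of the molecule. A4 would still need the whole arene problem solved as in Alternative 1, so the convergence adds steps instead of removing them and leaves the demanding part untouched.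

Key step: step 7

Assumption: the (R,R)-ProPhenol ligand is taken to deliver the alkynyl group to the Re face of aldehyde 8; if the sense of induction is the opposite, the (S,S)-ligand is used and nothing else changes.

## Route

**Step 1**
Reactants: 1 (S)-pent-4-yn-2-ol; 2 11-bromoundec-1-ene
Product: 3 (S)-hexadec-15-en-4-yn-2-ol
Conditions: n-BuLi (2.1 equiv), THF, −78 to −20 °C; DMPU, then 2, −20 °C to rt; then H2O
Reagents that add atoms: none
Why: Alkylation of the O,C-dilithio derivative of a homopropargylic alcohol; the acetylide carbon is far more nucleophilic towards a primary bromide than the lithium alkoxide, so C–C bond formation should dominate. The C2 stereocenter of 1 is not involved.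

**Step 2**
Reactants: 3 (S)-hexadec-15-en-4-yn-2-ol
Product: 5 (S)-2-hydroxyhexadec-15-en-5-one, via dihydrofuran 4 (not isolated)
Conditions: Ph3PAuCl (2 mol %), AgOTf (2 mol %), TsOH·H2O (5 mol %), THF/H2O 10:1, rt
Reagents that add atoms: water, O
Why: Hydroxyl-directed alkyne hydration under monovalent gold catalysis: 5-endo-dig attack of the C2 hydroxyl on the gold-activated alkyne and protodeauration give dihydrofuran 4, whose enol ether is hydrolysed in the same flask, so the ketone should land only on C5, the alkyne carbon remote from the hydroxyl. The terminal alkene is inert to the catalyst and C2 is untouched.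

**Step 3**
Reactants: 5 (S)-2-hydroxyhexadec-15-en-5-one
Product: 6 (S)-2-[(tert-butyldimethylsilyl)oxy]hexadec-15-en-5-one
Conditions: TBSCl, imidazole, DMF, rt
Reagents that add atoms: tert-butyldimethylsilyl chloride (TBSCl), CC(C)(C)[Si](C)(C)Cl
Why: Standard silylation of the open-chain form of the γ-hydroxy ketone, the cyclic hemiketal being drained through the equilibrium. The silyl ether keeps the hydroxyl from consuming the zinc reagent of step 5 and the diene of step 7.

**Step 4**
Reactants: 6 (S)-2-[(tert-butyldimethylsilyl)oxy]hexadec-15-en-5-one
Product: 8 (S)-14-[(tert-butyldimethylsilyl)oxy]-11-oxopentadecanal, via ozonide 7 (not isolated)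
Conditions: O3, CH2Cl2, −78 °C; then PPh3, −78 °C to rt
Reagents that add atoms: ozone, [O-][O+]=O
Why: Ozonolysis of a terminal alkene with reductive work-up; the ketone and the silyl ether are inert to ozone at −78 °C and no stereocenter is touched.

**Step 5**
Reactants: 8 (S)-14-[(tert-butyldimethylsilyl)oxy]-11-oxopentadecanal; 9 methyl propiolate
Product: 10 methyl (4S,17S)-17-[(tert-butyldimethylsilyl)oxy]-4-hydroxy-14-oxooctadec-2-ynoate
Conditions: (R,R)-ProPhenol (20 mol %), Me2Zn (3 equiv), 9 (3 equiv), Ph3PO (40 mol %), toluene, 4 °C; aq work-up
Reagents that add atoms: none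
Why: Catalytic asymmetric alkynylation of an aldehyde: the alkynylzinc formed from 9 and Me2Zn should add to the Re face of the aldehyde inside the chiral dinuclear zinc pocket of the ligand, which sets C4 (the future C3) as S. Alkynylzinc species do not attack the dialkyl ketone, and the C17 stereocenter is remote and untouched.

**Step 6**
Reactants: 11 3-methoxycyclohex-2-en-1-one
Product: 12 1-methoxy-3-(trimethylsilyloxy)cyclohexa-1,3-diene
Conditions: LiN(iPr)2 (LDA), THF, −78 °C; then TMSCl, −78 °C to rt; non-aqueous work-up, distillation
Reagents that add atoms: chlorotrimethylsilane (TMSCl), C[Si](C)(C)Cl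
Why: Kinetic deprotonation of the vinylogous ester at C6 (the α' position, as in Stork–Danheiser enolate chemistry) and O-silylation should give the 1-methoxy-3-silyloxy diene. No stereocenter is involved.

**Step 7**
Reactants: 10 methyl (4S,17S)-17-[(tert-butyldimethylsilyl)oxy]-4-hydroxy-14-oxooctadec-2-ynoate; 12 1-methoxy-3-(trimethylsilyloxy)cyclohexa-1,3-diene
Product: 16 (S)-5-hydroxy-3-[(S)-13-hydroxy-10-oxotetradecyl]-7-methoxyisobenzofuran-1(3H)-one, via trimethylsilyl ether 13 (not isolated), via bicyclo[2.2.2]octadiene adduct 14 (not isolated), via silylated benzoate 15 (not isolated)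
Conditions: BSA (1.2 equiv), o-xylene, 60 °C; then 12 (3 equiv), sealed tube, 160 °C; then 48% aq HF, MeCN, 0 °C to rt
Reagents that add atoms: none
Why: Alder–Rickert benzannulation followed by lactonisation. Silylation of the C4 hydroxyl first blocks isomerisation of the 4-hydroxy-2-ynoate to a 4-oxo-enoate and keeps a free OH away from the diene; the electron-rich diene 12 then adds to the ynoate in a normal-demand [4+2] cycloaddition to give 14, which at 160 °C loses ethene by [4+2] cycloreversion, so ring A is closed by cycloaddition (new bonds C3a–C4 and C7–C7a) and aromatised by extrusion. The regiochemistry the step needs (OMe on C7 next to the carboxyl-bearing C7a, silyloxy on C5 para to it) is secured by matched polarisation: the unsubstituted diene terminus, its most nucleophilic position, bonds to the β-carbon of the ynoate (future C3a), and the methoxy-bearing terminus bonds to the α-carbon (future C7a). Chemoselectivity rests on the ester-activated alkyne being the only dienophile present; the C14 ketone and the silyl ethers are inert under neutral thermal conditions. Aqueous HF then cleaves the aryl and benzylic trimethylsilyl ethers and the TBS ether, and the freed benzylic hydroxyl closes ring B by 5-exo-trig acyl substitution on the neighbouring methyl ester. No stereocenter is formed: C3 is the C4 carbinol carbon of 10, its C–O bond is never broken and its hydrogen is not removed under these conditions, so the S configuration set in step 5 is carried over, while the bridgehead centers of 14 vanish on aromatisation. The closest known reaction type is the Alder–Rickert synthesis of 4-hydroxy-2-methoxybenzoates and of phthalides from alkoxy- or silyloxycyclohexadienes and alk-2-ynoates.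

## Compound list

1 | (S)-pent-4-yn-2-ol | C[C@H](O)CC#C | starting material
2 | 11-bromoundec-1-ene | C=CCCCCCCCCCBr | starting material
3 | (S)-hexadec-15-en-4-yn-2-ol | C[C@H](O)CC#CCCCCCCCCCC=C | intermediate
4 | (S)-2-methyl-5-(undec-10-en-1-yl)-2,3-dihydrofuran | C[C@H]1CC=C(CCCCCCCCCC=C)O1 | intermediate (not isolated)
5 | (S)-2-hydroxyhexadec-15-en-5-one | C[C@H](O)CCC(=O)CCCCCCCCCC=C | intermediate
6 | (S)-2-[(tert-butyldimethylsilyl)oxy]hexadec-15-en-5-one | C[C@H](O[Si](C)(C)C(C)(C)C)CCC(=O)CCCCCCCCCC=C | intermediate
7 | (S)-2-[(tert-butyldimethylsilyl)oxy]-14-(1,2,4-trioxolan-3-yl)tetradecan-5-one (ozonide, ring carbon configuration undefined) | C[C@H](O[Si](C)(C)C(C)(C)C)CCC(=O)CCCCCCCCCC1OCOO1 | intermediate (not isolated)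
8 | (S)-14-[(tert-butyldimethylsilyl)oxy]-11-oxopentadecanal | C[C@H](O[Si](C)(C)C(C)(C)C)CCC(=O)CCCCCCCCCC=O | intermediate
9 | methyl propiolate | C#CC(=O)OC | starting material
10 | methyl (4S,17S)-17-[(tert-butyldimethylsilyl)oxy]-4-hydroxy-14-oxooctadec-2-ynoate | COC(=O)C#C[C@@H](O)CCCCCCCCCC(=O)CC[C@H](C)O[Si](C)(C)C(C)(C)C | intermediate
11 | 3-methoxycyclohex-2-en-1-one | COC1=CC(=O)CCC1 | starting material
12 | 1-methoxy-3-(trimethylsilyloxy)cyclohexa-1,3-diene | COC1=CC(O[Si](C)(C)C)=CCC1 | intermediate
13 | methyl (4S,17S)-17-[(tert-butyldimethylsilyl)oxy]-14-oxo-4-[(trimethylsilyl)oxy]octadec-2-ynoate | COC(=O)C#C[C@@H](O[Si](C)(C)C)CCCCCCCCCC(=O)CC[C@H](C)O[Si](C)(C)C(C)(C)C | intermediate (not isolated)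
14 | methyl 3-[(1S,14S)-14-[(tert-butyldimethylsilyl)oxy]-11-oxo-1-[(trimethylsilyl)oxy]pentadecyl]-1-methoxy-5-[(trimethylsilyl)oxy]bicyclo[2.2.2]octa-2,5-diene-2-carboxylate (bridgehead configuration undefined) | COC(=O)C1=C([C@@H](O[Si](C)(C)C)CCCCCCCCCC(=O)CC[C@H](C)O[Si](C)(C)C(C)(C)C)C2CCC1(OC)C=C2O[Si](C)(C)C | intermediate (not isolated)
15 | methyl 2-[(1S,14S)-14-[(tert-butyldimethylsilyl)oxy]-11-oxo-1-[(trimethylsilyl)oxy]pentadecyl]-6-methoxy-4-[(trimethylsilyl)oxy]benzoate | COC(=O)c1c(OC)cc(O[Si](C)(C)C)cc1[C@@H](O[Si](C)(C)C)CCCCCCCCCC(=O)CC[C@H](C)O[Si](C)(C)C(C)(C)C | intermediate (not isolated)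
16 | (S)-5-hydroxy-3-[(S)-13-hydroxy-10-oxotetradecyl]-7-methoxyisobenzofuran-1(3H)-one | COc1cc(O)cc2c1C(=O)O[C@H]2CCCCCCCCCC(=O)CC[C@H](C)O | target

## Step count and risks

Total step count: 7 (steps 1–5 and 7 in the main line, step 6 for the diene).
Longest linear sequence: 6 steps (steps 1, 2, 3, 4, 5, 7, from 1).

**Step 7 (key step).** The most likely failure is that cycloaddition to the β-branched, singly activated ynoate is slow. Thermal decay of the diene, or hydrolysis of its silyl enol ether by adventitious moisture before cycloreversion, would then compete with ring formation at the temperature that ethene extrusion requires.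

The fallback replaces cycloreversion by elimination as the aromatising event, so that much lower temperatures suffice. It sets out from 13 and comes back at 15. Acetyl chloride and 1,1-dichloroethene with AlCl3, followed by loss of HCl, give 4,4-dichlorobut-3-en-2-one F1. NaOMe in methanol converts this to 4,4-dimethoxybut-3-en-2-one F2, and LiN(iPr)2 then TMSCl give the acyclic vinylogous ketene acetal 1,1-dimethoxy-3-(trimethylsilyloxy)buta-1,3-diene F3. In toluene at 90–110 °C, F3 should add to 13 with the same regiochemistry to give methyl 2-[(1S,14S)-14-[(tert-butyldimethylsilyl)oxy]-11-oxo-1-[(trimethylsilyl)oxy]pentadecyl]-6,6-dimethoxy-4-[(trimethylsilyl)oxy]cyclohexa-1,4-diene-1-carboxylate F4. F4 loses methanol to give 15, and the HF treatment of step 7 then leads to 16 as before.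

**Step 5.** The most likely failure is insufficient facial selectivity with an unbranched, enolisable aldehyde, together with competing self-aldol condensation. An error here cannot be repaired later, because C3 epimers of 16 will not separate.

The fallback sets the center by reagent-controlled reduction instead of addition. It sets out from 8 and comes back at 10. Compound 9 is deprotonated with LiN(SiMe3)2 in THF at −78 °C and added to 8 to give methyl (17S)-17-[(tert-butyldimethylsilyl)oxy]-4-hydroxy-14-oxooctadec-2-ynoate as a mixture of C4 epimers F5. Dess–Martin oxidation gives methyl (S)-17-[(tert-butyldimethylsilyl)oxy]-4,14-dioxooctadec-2-ynoate F6. Reduction with (S)-Alpine-Borane (from (−)-α-pinene), which reduces alkynyl ketones far faster than dialkyl ketones, should return 10 with the 4S configuration.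

**Step 2.** The most likely failure is competition of undirected hydration, which would place the ketone on C4, or arrest at a cyclic ketal or enol ether stage.

The fallback builds the ketone by acyl substitution instead of alkyne hydration and bypasses steps 1–3. It sets out from 2 and comes back at 6. (S)-γ-Valerolactone is opened with MeNH(OMe)·HCl and Me3Al to (S)-4-hydroxy-N-methoxy-N-methylpentanamide F7, which is silylated (TBSCl, imidazole) to (S)-4-[(tert-butyldimethylsilyl)oxy]-N-methoxy-N-methylpentanamide F8. Undec-10-en-1-ylmagnesium bromide F9, made from 2 and Mg in THF, adds to F8 to give 6 directly.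

## Further compounds

F1 | step 7 | 4,4-dichlorobut-3-en-2-one | CC(=O)C=C(Cl)Cl
F2 | step 7 | 4,4-dimethoxybut-3-en-2-one | CC(=O)C=C(OC)OC
F3 | step 7 | 1,1-dimethoxy-3-(trimethylsilyloxy)buta-1,3-diene | C=C(O[Si](C)(C)C)C=C(OC)OC
F4 | step 7 | methyl 2-[(1S,14S)-14-[(tert-butyldimethylsilyl)oxy]-11-oxo-1-[(trimethylsilyl)oxy]pentadecyl]-6,6-dimethoxy-4-[(trimethylsilyl)oxy]cyclohexa-1,4-diene-1-carboxylate | COC(=O)C1=C([C@@H](O[Si](C)(C)C)CCCCCCCCCC(=O)CC[C@H](C)O[Si](C)(C)C(C)(C)C)CC(O[Si](C)(C)C)=CC1(OC)OC
F5 | step 5 | methyl (17S)-17-[(tert-butyldimethylsilyl)oxy]-4-hydroxy-14-oxooctadec-2-ynoate (mixture of C4 epimers) | COC(=O)C#CC(O)CCCCCCCCCC(=O)CC[C@H](C)O[Si](C)(C)C(C)(C)C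
F6 | step 5 | methyl (S)-17-[(tert-butyldimethylsilyl)oxy]-4,14-dioxooctadec-2-ynoate | COC(=O)C#CC(=O)CCCCCCCCCC(=O)CC[C@H](C)O[Si](C)(C)C(C)(C)C
F7 | step 2 | (S)-4-hydroxy-N-methoxy-N-methylpentanamide | C[C@H](O)CCC(=O)N(C)OC
F8 | step 2 | (S)-4-[(tert-butyldimethylsilyl)oxy]-N-methoxy-N-methylpentanamide | C[C@H](O[Si](C)(C)C(C)(C)C)CCC(=O)N(C)OC
F9 | step 2 | undec-10-en-1-ylmagnesium bromide | C=CCCCCCCCCC[Mg]Br
A1 | alternative 1 | methyl 4-(benzyloxy)-2-bromo-6-methoxybenzoate | COC(=O)c1c(OC)cc(OCc2ccccc2)cc1Br
A2 | alternative 1 | methyl 4-(benzyloxy)-2-[(S)-14-[(tert-butyldimethylsilyl)oxy]-11-oxopentadecanoyl]-6-methoxybenzoate | COC(=O)c1c(OC)cc(OCc2ccccc2)cc1C(=O)CCCCCCCCCC(=O)CC[C@H](C)O[Si](C)(C)C(C)(C)C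
A3 | alternative 2 | (3S,16S)-16-[(tert-butyldimethylsilyl)oxy]-13-oxoheptadec-1-yn-3-yl 3-methoxyprop-2-ynoate | COC#CC(=O)O[C@H](C#C)CCCCCCCCCC(=O)CC[C@H](C)O[Si](C)(C)C(C)(C)C
A4 | alternative 3 | (S)-3-(9-bromononyl)-5-[(tert-butyldimethylsilyl)oxy]-7-methoxyisobenzofuran-1(3H)-one | COc1cc(O[Si](C)(C)C(C)(C)C)cc2c1C(=O)O[C@H]2CCCCCCCCCBr
A5 | alternative 3 | (S)-4-[(tert-butyldimethylsilyl)oxy]pentanoyl chloride | C[C@H](O[Si](C)(C)C(C)(C)C)CCC(Cl)=O
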